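Locants used in the text (not the nomenclature locants of the names): ring A is C1 (OMe), C2 (Me), C3 (C=O), C4 (spiro), C5 (C=O), C6 (CMe2); ring B is C4, C7 (CH2), C8 (homoprenyl), C9 (=CH), C10 (CH2), C11 (CH–iPr); C12 and C13 are the two allyl carbons attached to C11 before hydrogenation (C12 bears the methyl group, C13 is terminal).

## Analysis of the target

Compound 31 is a spiro[5.5]undecane. Ring A is a cyclohexene-1,3-dione in which C3 is the carbonyl of a β-methoxy enone (C1(OMe)=C2(Me)–C3=O) and C5 is an isolated ketone next to the quaternary C6 with two methyl groups. Ring B is a cyclohexene with a trisubstituted C8=C9 alkene, a 4-methylpent-3-enyl chain on C8 and an isopropyl group on C11. The two stereocentres are adjacent: the quaternary spiro carbon C4 (R) and C11 (S); on ring B the C3 carbonyl lies on the same face as the isopropyl group and the C5 carbonyl on the opposite face. C4 is stereogenic only because C3 and C5 differ two bonds further out (C2 is sp2 with one methyl, C6 is sp3 with two), so any intermediate whose ring A can tautomerise between its two arms loses this centre. Sensitive groups are the vinylogous methyl ester (aqueous acid), the non-enolisable 1,3-dicarbonyl unit across C4 (retro-Claisen cleavage by hard nucleophiles) and two trisubstituted alkenes (strong acid, electrophiles, unselective hydrogenation). The difficulty is a quaternary spiro centre next to a tertiary centre whose relative configuration is defined against two nearly identical carbonyl arms, together with a gem-dimethyl carbon that no aromatic precursor can carry. The strategy rests on ring A being a dearomatised, C-methylated phloroglucinol monomethyl ether in which C4 carries both ring B bonds. Ring A can therefore come from a flat, mirror-symmetric arene that attacks through C4 an allyl unit tethered by C7–C10, forming C4–C11.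

## Retrosynthetic reasoning

31 to 29 through 30 (C6–CH3). The second methyl on C6 is cut first, because an arene cannot hold two methyl groups on one ring carbon and this bond must therefore follow dearomatisation. It is traced through siloxycyclopropane 30 to silyl enol ether 29: a carbenoid adds to the C5=C6 bond as a unit, so the new carbon is placed on the silyl-bearing arm without a free enolate, which would make the C3 and C5 arms equivalent. Forward, methylene transfer to C5=C6 and proton-induced cleavage of the C5–CH2 bond are needed.

29 to 28 (isopropyl from isopropenyl). An allylic substitution at C11 leaves an isopropenyl group, so the isopropyl group is traced to it. Forward, the only 1,1-disubstituted alkene must be hydrogenated in the presence of trisubstituted and tetrasubstituted ones.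

28 to 27 (C4–C11, the key disconnection). Of the two ring B bonds at C4, C4–C7 is an ordinary benzylic bond that is easily made early on an arene. C4–C11 is the bond whose formation creates both stereocentres, so it is the one to cut. This gives phenol 27 with an allylic carbonate at the end of the tether; the only small ring open to it is the six-membered ring B. One phenol oxygen carries a silyl group so that, after dearomatisation, C3 is a ketone and C5 a silyl enol ether. The step delivers ring B, the spiro carbon and C11 in one catalytic operation.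

27 to 24 through 26 and 25 (oxygen functions). The arene of 26 has a mirror plane through C1 and C4, so silylation of either phenol gives the same compound 27. The phenols are freed from their acetal protection (25 to 26) only after the primary allylic alcohol of 24 has been turned into the carbonate, so that the chloroformate meets no free phenol.

24 to 20 and 21 through 23 (C11=C12). The trisubstituted alkene that becomes the allyl unit is cut by a Wittig disconnection to stabilised ylide 21 and the aldehyde 22 derived from alcohol 20. This gives the E geometry and places the leaving group on C13; 22 is β,γ-unsaturated and is therefore trapped as it forms.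

20 to 9 and 16 through 19 (aryl–C7). The arene is joined to the chain as an aryl nucleophile attacking the primary allylic bromide 16. Both ring methyl groups are already in 9, because the benzylic and allylic C7 methylene of 19 would not survive a later ring metalation.

16 to 12 and 13 through 15 and 14; 12 to 10 and 11 (C8=C9). The Z-trisubstituted alkene is cut by a Z-selective Horner–Wadsworth–Emmons disconnection to the α-homoprenyl phosphonate 12 and aldehyde 13. This puts the ester carbon (C7) cis to C10, the geometry that ring B needs, and leaves the two chain ends differentiated as ester and silyl ether. Phosphonate 12 comes from 10 and bromide 11 by alkylation.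

9 to 1 through 8, 4 and 2 (arene). All three oxygens come from 1. The position between the two acetal-protected oxygens (future C4) is the most acidic ring position, so it is blocked with silicon (4), the two positions flanking the methoxy group are then methylated (8), and silicon is exchanged for iodine (9) to unmask C4 as the nucleophilic site.

## Alternatives that were turned down

Alternative 1: The C10–C11 bond and a temporary C4–C9 bond are cut, so that C4, C9, C10 and C11 first form a cyclobutane. Forward, a visible-light [2+2] cycloaddition of the Lewis-acid-bound enoyl imidazole A2 in its triplet state with the silyl enyne A3 gives cyclobutane A1. The alkyne is later turned into a vinyl group carrying C7 and the homoprenyl chain, and a vinylcyclobutane-to-cyclohexene shift moves C4 from C9 to C7. In its favour, the cycloaddition of acyl imidazoles under chiral Lewis acid control is well established, and on control of C11 it is at least as strong as the chosen route. Against it, C4 in A1 is tertiary and carries only one carbonyl arm. The spiro centre, the second arm, the methoxy enone and the gem-dimethyl carbon all have to be built afterwards, with nothing that tells C3 from C5 relative to C11, and the ring expansion needs forcing conditions. The chosen route makes ring B and the spiro carbon in one step on a complete ring A and is much shorter after the key step; it gives up the stronger precedent for C11 in return.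

Alternative 2: Ring B is made first and ring A is cut at C4–C5 (and later C2–C3 and C1–C6). Forward, an isopropylcopper nucleophile with a chiral ferrocenyl diphosphine adds to C11 of diene ester A5 and the enolate is C-acylated at C4 by an isobutyryl electrophile, giving A4 with the ester cis to isopropyl. In its favour, trans trapping of the enolate is a reliable way to set C4 against C11. The two carbonyl arms of A4 are also constitutionally different and the gem-dimethyl carbon is brought in with the acyl group, so no late methylation on a pseudo-symmetric ring is needed; on this point it is stronger than the chosen route. Against it, C-acylation of a fully substituted, hindered ester enolate competes with O-acylation, and the skipped diene A5 aromatises or conjugates easily. Ring A still needs two further C–C bonds, and the final O-methylation of an unsymmetrical 1,3-diketone can place the methoxy group on either oxygen. The chosen route fixes the methoxy position from the start, because it is the central oxygen of the symmetric arene.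

Alternative 3: Both ring B bonds at C4 are cut (C4–C7 and C4–C11). Forward, the ring A dione A7 adds twice through C4 to the cross-conjugated dienone A8, first at the C7 methylene and then at C11, to give spiro cyclohexanone A6; the C9 ketone is then converted into the C8=C9 alkene. In its favour it is the shortest plan, ring A arrives complete with methoxy and gem-dimethyl groups, and two C–C bonds and the spiro centre form at once; in step economy it is clearly stronger than the chosen route. Against it, the two carbonyls of A7 differ only at a distance, so the second, ring-closing Michael addition has little to decide whether C3 or C5 ends up cis to the C11 substituent. Absolute control would require asymmetric catalysis on a hindered diketone nucleophile, A8 is a polymerisable vinyl ketone, and removal of the C9 ketone needs regioselective enol derivatisation toward C8 beside two other carbonyl groups. The chosen route is longer but gives a ligand handle on C11 and a designed relay (one silylated oxygen) for C4.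

Key step: step 16

Assumption: the sense of induction of the chiral diphosphine on this substrate cannot be derived with certainty; the first run settles the choice of ligand enantiomer.

## Steps

Step 1
Reactants: 1 resorcinol ether 5-methoxybenzene-1,3-diol
Product: 2 bis(methoxymethyl) ether 1-methoxy-3,5-bis(methoxymethoxy)benzene
Conditions: MOMCl, i-Pr2NEt, CH2Cl2, 0 °C → rt
Reagents that add atoms: chloromethyl methyl ether, COCCl
Why: O-alkylation of both phenols; the acetal ethers direct ortho-lithiation and are stable to organolithium, hydride and fluoride reagents used later.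

Step 2
Reactants: 2 bis(methoxymethyl) ether 1-methoxy-3,5-bis(methoxymethoxy)benzene
Product: 4 [4-methoxy-2,6-bis(methoxymethoxy)phenyl]trimethylsilane, via aryllithium 3 (not isolated)
Conditions: n-BuLi, THF, 0 °C; then Me3SiCl, 0 °C → rt
Reagents that add atoms: chlorotrimethylsilane, C[Si](C)(C)Cl
Why: Directed ortho-metalation; the C–H between the two acetal ethers (future C4) is the most acidic, and silylation blocks it so that the next lithiations must occur beside the methoxy group.

Step 3
Reactants: 4 [4-methoxy-2,6-bis(methoxymethoxy)phenyl]trimethylsilane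
Product: 8 [4-methoxy-2,6-bis(methoxymethoxy)-3,5-dimethylphenyl]trimethylsilane, via aryllithium 5 (not isolated), via monomethyl arylsilane 6 (not isolated), via aryllithium 7 (not isolated)
Conditions: n-BuLi, TMEDA, THF, −78 → 0 °C; MeI (1.0 equiv), −78 °C → rt; then n-BuLi, −78 → 0 °C; MeI, −78 °C → rt
Reagents that add atoms: iodomethane, CI
Why: Iterative directed ortho-metalation and methylation at the only ring C–H positions left, each flanked by an acetal ether and the methoxy group; this places the two methyl groups of future C2 and C6 before any sensitive chain is present.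

Step 4
Reactants: 8 [4-methoxy-2,6-bis(methoxymethoxy)-3,5-dimethylphenyl]trimethylsilane
Product: 9 aryl iodide 2-iodo-5-methoxy-1,3-bis(methoxymethoxy)-4,6-dimethylbenzene
Conditions: ICl, CH2Cl2, −78 → 0 °C
Reagents that add atoms: iodine monochloride, ClI
Why: Ipso-iododesilylation (electrophilic aromatic substitution at the silicon-bearing carbon of an electron-rich arylsilane); no other ring position is free, so only the blocked carbon reacts.

Step 5
Reactants: 10 ethyl 2-(diphenoxyphosphoryl)acetate; 11 homoprenyl bromide 5-bromo-2-methylpent-2-ene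
Product: 12 ethyl 2-(diphenoxyphosphoryl)-6-methylhept-5-enoate (racemic)
Conditions: NaH, DMSO, rt; then 11, NaI (cat.), rt → 50 °C
Reagents that add atoms: none
Why: C-alkylation of the stabilised phosphonate carbanion by a primary halide (iodide formed in situ); the carbanion is too weakly basic to eliminate the homoallylic bromide to a significant extent.

Step 6
Reactants: 12 ethyl 2-(diphenoxyphosphoryl)-6-methylhept-5-enoate; 13 aldehyde 3-[(tert-butyldimethylsilyl)oxy]propanal
Product: 14 ethyl (2Z)-2-{3-[(tert-butyldimethylsilyl)oxy]propylidene}-6-methylhept-5-enoate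
Conditions: NaH, THF, −78 °C; then 13, −78 → 0 °C
Reagents that add atoms: none
Why: Z-selective Horner–Wadsworth–Emmons olefination with a diaryl phosphonate: fast, irreversible collapse of the syn adduct leaves the ester carbon (C7) cis to the new CH2 (C10), the geometry ring B requires.

Step 7
Reactants: 14 ethyl (2Z)-2-{3-[(tert-butyldimethylsilyl)oxy]propylidene}-6-methylhept-5-enoate
Product: 15 (2Z)-2-{3-[(tert-butyldimethylsilyl)oxy]propylidene}-6-methylhept-5-en-1-ol
Conditions: i-Bu2AlH, CH2Cl2, −78 °C
Reagents that add atoms: none
Why: 1,2-Reduction of the enoate to the allylic alcohol; alkene geometry and silyl ether are untouched.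

Step 8
Reactants: 15 (2Z)-2-{3-[(tert-butyldimethylsilyl)oxy]propylidene}-6-methylhept-5-en-1-ol
Product: 16 {[(3Z)-4-(bromomethyl)-8-methylnona-3,7-dien-1-yl]oxy}(tert-butyl)dimethylsilane
Conditions: CBr4, PPh3, CH2Cl2, 0 °C
Reagents that add atoms: carbon tetrabromide, BrC(Br)(Br)Br
Why: Appel reaction, SN2 at the primary allylic carbon under neutral conditions, so the Z alkene and the silyl ether persist; the bromide is used without storage.

Step 9
Reactants: 9 aryl iodide 2-iodo-5-methoxy-1,3-bis(methoxymethoxy)-4,6-dimethylbenzene; 16 {[(3Z)-4-(bromomethyl)-8-methylnona-3,7-dien-1-yl]oxy}(tert-butyl)dimethylsilane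
Product: 19 tert-butyl{[(3Z)-4-{[4-methoxy-2,6-bis(methoxymethoxy)-3,5-dimethylphenyl]methyl}-8-methylnona-3,7-dien-1-yl]oxy}dimethylsilane, via aryllithium 17 (not isolated), via arylcopper 18 (not isolated)
Conditions: t-BuLi (2.1 equiv), Et2O, −78 °C; CuBr·SMe2, THF, −78 → −40 °C; then 16, −78 → 0 °C
Reagents that add atoms: none
Why: Iodine–lithium exchange, transmetalation to monovalent copper and SN2 allylation, the reaction type used for aryl–geranyl couplings of bis-acetal-protected resorcinols. The aryl group with two ortho substituents should attack the primary C7 and not the secondary γ-carbon, with retention of the alkene geometry.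

Step 10
Reactants: 19 tert-butyl{[(3Z)-4-{[4-methoxy-2,6-bis(methoxymethoxy)-3,5-dimethylphenyl]methyl}-8-methylnona-3,7-dien-1-yl]oxy}dimethylsilane
Product: 20 (3Z)-4-{[4-methoxy-2,6-bis(methoxymethoxy)-3,5-dimethylphenyl]methyl}-8-methylnona-3,7-dien-1-ol
Conditions: Bu4NF, THF, 0 °C → rt
Reagents that add atoms: none
Why: Fluoride cleavage of the primary silyl ether; acetal ethers and alkenes are inert.

Step 11
Reactants: 20 (3Z)-4-{[4-methoxy-2,6-bis(methoxymethoxy)-3,5-dimethylphenyl]methyl}-8-methylnona-3,7-dien-1-ol; 21 ethyl 2-(triphenyl-λ5-phosphanylidene)propanoate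
Product: 23 ethyl (2E,5Z)-6-{[4-methoxy-2,6-bis(methoxymethoxy)-3,5-dimethylphenyl]methyl}-2,10-dimethylundeca-2,5,9-trienoate, via aldehyde 22 (not isolated)
Conditions: Dess–Martin periodinane, NaHCO3, CH2Cl2, 0 °C; then 21, rt
Reagents that add atoms: none
Why: Dess–Martin oxidation followed in the same flask by a Wittig reaction with a stabilised ylide, so that the β,γ-unsaturated aldehyde is consumed before it can isomerise into conjugation; the α-methyl stabilised ylide should give the E enoate (C10 trans to the ester).

Step 12
Reactants: 23 ethyl (2E,5Z)-6-{[4-methoxy-2,6-bis(methoxymethoxy)-3,5-dimethylphenyl]methyl}-2,10-dimethylundeca-2,5,9-trienoate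
Product: 24 (2E,5Z)-6-{[4-methoxy-2,6-bis(methoxymethoxy)-3,5-dimethylphenyl]methyl}-2,10-dimethylundeca-2,5,9-trien-1-ol
Conditions: i-Bu2AlH, CH2Cl2, −78 °C
Reagents that add atoms: none
Why: 1,2-Reduction of the enoate to the primary allylic alcohol without touching the skipped diene.

Step 13
Reactants: 24 (2E,5Z)-6-{[4-methoxy-2,6-bis(methoxymethoxy)-3,5-dimethylphenyl]methyl}-2,10-dimethylundeca-2,5,9-trien-1-ol
Product: 25 (2E,5Z)-6-{[4-methoxy-2,6-bis(methoxymethoxy)-3,5-dimethylphenyl]methyl}-2,10-dimethylundeca-2,5,9-trien-1-yl methyl carbonate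
Conditions: ClCO2Me, pyridine, CH2Cl2, 0 °C
Reagents that add atoms: methyl chloroformate, COC(=O)Cl
Why: O-acylation of the only free hydroxyl group (both phenols are still masked); the methyl carbonate is a leaving group that releases its own base on ionisation.

Step 14
Reactants: 25 (2E,5Z)-6-{[4-methoxy-2,6-bis(methoxymethoxy)-3,5-dimethylphenyl]methyl}-2,10-dimethylundeca-2,5,9-trien-1-yl methyl carbonate
Product: 26 (2E,5Z)-6-[(2,6-dihydroxy-4-methoxy-3,5-dimethylphenyl)methyl]-2,10-dimethylundeca-2,5,9-trien-1-yl methyl carbonate
Conditions: HCl (1.25 M in MeOH), MeOH/THF, 0 °C → rt, argon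
Reagents that add atoms: none
Why: Acid-catalysed acetal exchange removes both protecting groups as the formaldehyde acetal of the solvent; in methanol the methyl carbonate can only exchange with itself. Cold dilute acid is chosen so that the new phenol does not add to the C8=C9 alkene.

Step 15
Reactants: 26 (2E,5Z)-6-[(2,6-dihydroxy-4-methoxy-3,5-dimethylphenyl)methyl]-2,10-dimethylundeca-2,5,9-trien-1-yl methyl carbonate
Product: 27 (2E,5Z)-6-[(2-{[tert-butyl(dimethyl)silyl]oxy}-6-hydroxy-4-methoxy-3,5-dimethylphenyl)methyl]-2,10-dimethylundeca-2,5,9-trien-1-yl methyl carbonate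
Conditions: TBSCl (1.05 equiv), imidazole, DMF, 0 °C
Reagents that add atoms: tert-butyldimethylsilyl chloride, CC(C)(C)[Si](C)(C)Cl
Why: Silylation of one of two equivalent phenols; the arene has a mirror plane through C1 and C4, so either oxygen gives the same compound, and unreacted diol and bis-silyl ether are recycled.

Step 16
Reactants: 27 (2E,5Z)-6-[(2-{[tert-butyl(dimethyl)silyl]oxy}-6-hydroxy-4-methoxy-3,5-dimethylphenyl)methyl]-2,10-dimethylundeca-2,5,9-trien-1-yl methyl carbonate
Product: 28 (6S,11S)-5-{[tert-butyl(dimethyl)silyl]oxy}-3-methoxy-2,4-dimethyl-8-(4-methylpent-3-en-1-yl)-11-(prop-1-en-2-yl)spiro[5.5]undeca-2,4,8-trien-1-one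
Conditions: Pd2(dba)3·CHCl3 (2.5 mol %), trans-N,N′-(cyclohexane-1,2-diyl)bis[2-(diphenylphosphanyl)benzamide] (7.5 mol %) of the handedness that delivers (6S,11S)-28, CH2Cl2, 0 °C → rt
Reagents that add atoms: none
Why: Zerovalent palladium ionises the allylic carbonate, CO2 is lost and the methoxide formed deprotonates the free phenol, giving a phenoxide and a 2-methylallylpalladium complex held together by the tether. The phenoxide attacks through its ortho carbon C4 at the allyl terminus C11 on the face opposite to palladium; this forms C4–C11, breaks aromaticity and closes ring B in a 6-exo mode, the cis C8=C9 alkene keeping C7 and C10 on the same side. The closest known reaction type is the palladium-catalysed intramolecular asymmetric allylic dearomatisation of phenols bearing a tethered allyl carbonate. C11 is set by the ligand: the two faces of the allyl complex interconvert through the η1 form at the unsubstituted terminus C13, so the chiral pocket selects which face is attacked. C4 is set relative to C11 by the substrate: the flat arene differs on its two sides only by O–H versus O–Si, and in the chair-like closure the bulky silyloxy arm should turn away from the allyl and ligand side, which places the future C3 carbonyl cis to the C11 substituent as in 31. The step needs C- over O-alkylation and attack at C11 over C13; both follow from ring size, since the alternatives are eight- or ten-membered rings. The silyl group then stores the C4 configuration, because C3 (ketone) and C5 (silyl enol ether) cannot exchange roles by tautomerism. The product is a vinylogous silyl ester and is handled dry, on base-washed silica only.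

Step 17
Reactants: 28 (6S,11S)-5-{[tert-butyl(dimethyl)silyl]oxy}-3-methoxy-2,4-dimethyl-8-(4-methylpent-3-en-1-yl)-11-(prop-1-en-2-yl)spiro[5.5]undeca-2,4,8-trien-1-one
Product: 29 (6S,11S)-5-{[tert-butyl(dimethyl)silyl]oxy}-3-methoxy-2,4-dimethyl-8-(4-methylpent-3-en-1-yl)-11-(propan-2-yl)spiro[5.5]undeca-2,4,8-trien-1-one
Conditions: H2 (1 atm), RhCl(PPh3)3 (10 mol %), benzene, rt
Reagents that add atoms: none
Why: Homogeneous hydrogenation with this rhodium catalyst reduces a 1,1-disubstituted alkene much faster than trisubstituted or tetrasubstituted ones; the neutral medium spares the silyl dienol ether and no stereocentre is touched.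

Step 18
Reactants: 29 (6S,11S)-5-{[tert-butyl(dimethyl)silyl]oxy}-3-methoxy-2,4-dimethyl-8-(4-methylpent-3-en-1-yl)-11-(propan-2-yl)spiro[5.5]undeca-2,4,8-trien-1-one
Product: 30 siloxycyclopropane (2S,6′S)-1-{[tert-butyl(dimethyl)silyl]oxy}-5-methoxy-4,6-dimethyl-3′-(4-methylpent-3-en-1-yl)-6′-(propan-2-yl)spiro[bicyclo[4.1.0]hept-4-ene-2,1′-cyclohex-3′-en]-3-one (cis-fused cyclopropane; either face)
Conditions: Et2Zn, CH2I2, CH2Cl2, 0 °C → rt
Reagents that add atoms: diiodomethane, ICI
Why: Simmons–Smith cyclopropanation; the electrophilic zinc carbenoid adds to the most electron-rich C=C, the silyl enol ether C5=C6, while the methoxy enone C1=C2 is deactivated by its carbonyl. No free enolate is formed, so C3 and C5 stay distinct; the two new cyclopropane centres need no control because both lose their stereogenicity in step 19.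

Step 19
Reactants: 30 siloxycyclopropane (2S,6′S)-1-{[tert-butyl(dimethyl)silyl]oxy}-5-methoxy-4,6-dimethyl-3′-(4-methylpent-3-en-1-yl)-6′-(propan-2-yl)spiro[bicyclo[4.1.0]hept-4-ene-2,1′-cyclohex-3′-en]-3-one
Product: 31 (6R,11S)-3-methoxy-2,4,4-trimethyl-8-(4-methylpent-3-en-1-yl)-11-(propan-2-yl)spiro[5.5]undeca-2,8-diene-1,5-dione
Conditions: HCl (0.5 M, anhydrous) in MeOH/CH2Cl2, 0 °C → rt
Reagents that add atoms: none
Why: Protonolysis of a siloxycyclopropane: the proton attacks the unsubstituted CH2 and the C5–CH2 bond breaks with assistance from oxygen, giving the C5 ketone and the second methyl on C6. Anhydrous methanolic acid spares the vinylogous methyl ester; the spiro descriptor changes from S to R only because C5 now outranks C3, the geometry being unchanged.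

## Compound list

1 | 5-methoxybenzene-1,3-diol | COc1cc(O)cc(O)c1 | starting material
2 | 1-methoxy-3,5-bis(methoxymethoxy)benzene | COCOc1cc(OC)cc(OCOC)c1 | intermediate
3 | [4-methoxy-2,6-bis(methoxymethoxy)phenyl]lithium | [Li]c1c(OCOC)cc(OC)cc1OCOC | intermediate
4 | [4-methoxy-2,6-bis(methoxymethoxy)phenyl]trimethylsilane | COCOc1cc(OC)cc(OCOC)c1[Si](C)(C)C | intermediate
5 | [6-methoxy-2,4-bis(methoxymethoxy)-3-(trimethylsilyl)phenyl]lithium | [Li]c1c(OC)cc(OCOC)c([Si](C)(C)C)c1OCOC | intermediate
6 | [4-methoxy-2,6-bis(methoxymethoxy)-3-methylphenyl]trimethylsilane | COCOc1cc(OC)c(C)c(OCOC)c1[Si](C)(C)C | intermediate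
7 | [2-methoxy-4,6-bis(methoxymethoxy)-3-methyl-5-(trimethylsilyl)phenyl]lithium | [Li]c1c(OC)c(C)c(OCOC)c([Si](C)(C)C)c1OCOC | intermediate
8 | [4-methoxy-2,6-bis(methoxymethoxy)-3,5-dimethylphenyl]trimethylsilane | COCOc1c(C)c(OC)c(C)c(OCOC)c1[Si](C)(C)C | intermediate
9 | 2-iodo-5-methoxy-1,3-bis(methoxymethoxy)-4,6-dimethylbenzene | COCOc1c(C)c(OC)c(C)c(OCOC)c1I | intermediate
10 | ethyl 2-(diphenoxyphosphoryl)acetate | CCOC(=O)CP(=O)(Oc1ccccc1)Oc1ccccc1 | starting material
11 | 5-bromo-2-methylpent-2-ene | CC(C)=CCCBr | starting material
12 | ethyl 2-(diphenoxyphosphoryl)-6-methylhept-5-enoate (racemic) | CCOC(=O)C(CCC=C(C)C)P(=O)(Oc1ccccc1)Oc1ccccc1 | intermediate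
13 | 3-[(tert-butyldimethylsilyl)oxy]propanal | O=CCCO[Si](C)(C)C(C)(C)C | starting material
14 | ethyl (2Z)-2-{3-[(tert-butyldimethylsilyl)oxy]propylidene}-6-methylhept-5-enoate | CCOC(=O)/C(CCC=C(C)C)=C\CCO[Si](C)(C)C(C)(C)C | intermediate
15 | (2Z)-2-{3-[(tert-butyldimethylsilyl)oxy]propylidene}-6-methylhept-5-en-1-ol | OC/C(CCC=C(C)C)=C\CCO[Si](C)(C)C(C)(C)C | intermediate
16 | {[(3Z)-4-(bromomethyl)-8-methylnona-3,7-dien-1-yl]oxy}(tert-butyl)dimethylsilane | BrC/C(CCC=C(C)C)=C\CCO[Si](C)(C)C(C)(C)C | intermediate
17 | [4-methoxy-2,6-bis(methoxymethoxy)-3,5-dimethylphenyl]lithium | [Li]c1c(OCOC)c(C)c(OC)c(C)c1OCOC | intermediate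
18 | [4-methoxy-2,6-bis(methoxymethoxy)-3,5-dimethylphenyl]copper | [Cu]c1c(OCOC)c(C)c(OC)c(C)c1OCOC | intermediate
19 | tert-butyl{[(3Z)-4-{[4-methoxy-2,6-bis(methoxymethoxy)-3,5-dimethylphenyl]methyl}-8-methylnona-3,7-dien-1-yl]oxy}dimethylsilane | COCOc1c(C)c(OC)c(C)c(OCOC)c1C/C(CCC=C(C)C)=C\CCO[Si](C)(C)C(C)(C)C | intermediate
20 | (3Z)-4-{[4-methoxy-2,6-bis(methoxymethoxy)-3,5-dimethylphenyl]methyl}-8-methylnona-3,7-dien-1-ol | COCOc1c(C)c(OC)c(C)c(OCOC)c1C/C(CCC=C(C)C)=C\CCO | intermediate
21 | ethyl 2-(triphenyl-λ5-phosphanylidene)propanoate | CCOC(=O)C(C)=P(c1ccccc1)(c1ccccc1)c1ccccc1 | starting material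
22 | (3Z)-4-{[4-methoxy-2,6-bis(methoxymethoxy)-3,5-dimethylphenyl]methyl}-8-methylnona-3,7-dienal | COCOc1c(C)c(OC)c(C)c(OCOC)c1C/C(CCC=C(C)C)=C\CC=O | intermediate
23 | ethyl (2E,5Z)-6-{[4-methoxy-2,6-bis(methoxymethoxy)-3,5-dimethylphenyl]methyl}-2,10-dimethylundeca-2,5,9-trienoate | COCOc1c(C)c(OC)c(C)c(OCOC)c1C/C(CCC=C(C)C)=C\C/C=C(\C)C(=O)OCC | intermediate
24 | (2E,5Z)-6-{[4-methoxy-2,6-bis(methoxymethoxy)-3,5-dimethylphenyl]methyl}-2,10-dimethylundeca-2,5,9-trien-1-ol | COCOc1c(C)c(OC)c(C)c(OCOC)c1C/C(CCC=C(C)C)=C\C/C=C(\C)CO | intermediate
25 | (2E,5Z)-6-{[4-methoxy-2,6-bis(methoxymethoxy)-3,5-dimethylphenyl]methyl}-2,10-dimethylundeca-2,5,9-trien-1-yl methyl carbonate | COCOc1c(C)c(OC)c(C)c(OCOC)c1C/C(CCC=C(C)C)=C\C/C=C(\C)COC(=O)OC | intermediate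
26 | (2E,5Z)-6-[(2,6-dihydroxy-4-methoxy-3,5-dimethylphenyl)methyl]-2,10-dimethylundeca-2,5,9-trien-1-yl methyl carbonate | COc1c(C)c(O)c(C/C(CCC=C(C)C)=C\C/C=C(\C)COC(=O)OC)c(O)c1C | intermediate
27 | (2E,5Z)-6-[(2-{[tert-butyl(dimethyl)silyl]oxy}-6-hydroxy-4-methoxy-3,5-dimethylphenyl)methyl]-2,10-dimethylundeca-2,5,9-trien-1-yl methyl carbonate | COc1c(C)c(O)c(C/C(CCC=C(C)C)=C\C/C=C(\C)COC(=O)OC)c(O[Si](C)(C)C(C)(C)C)c1C | intermediate
28 | (6S,11S)-5-{[tert-butyl(dimethyl)silyl]oxy}-3-methoxy-2,4-dimethyl-8-(4-methylpent-3-en-1-yl)-11-(prop-1-en-2-yl)spiro[5.5]undeca-2,4,8-trien-1-one | COC1=C(C)C(=O)[C@]2(CC(CCC=C(C)C)=CC[C@H]2C(C)=C)C(O[Si](C)(C)C(C)(C)C)=C1C | intermediate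
29 | (6S,11S)-5-{[tert-butyl(dimethyl)silyl]oxy}-3-methoxy-2,4-dimethyl-8-(4-methylpent-3-en-1-yl)-11-(propan-2-yl)spiro[5.5]undeca-2,4,8-trien-1-one | COC1=C(C)C(=O)[C@]2(CC(CCC=C(C)C)=CC[C@H]2C(C)C)C(O[Si](C)(C)C(C)(C)C)=C1C | intermediate
30 | (2S,6′S)-1-{[tert-butyl(dimethyl)silyl]oxy}-5-methoxy-4,6-dimethyl-3′-(4-methylpent-3-en-1-yl)-6′-(propan-2-yl)spiro[bicyclo[4.1.0]hept-4-ene-2,1′-cyclohex-3′-en]-3-one, cis-fused cyclopropane, the two cyclopropane ring-fusion carbons left undefined | COC1=C(C)C(=O)[C@]2(CC(CCC=C(C)C)=CC[C@H]2C(C)C)C3(O[Si](C)(C)C(C)(C)C)CC13C | intermediate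
31 | (6R,11S)-3-methoxy-2,4,4-trimethyl-8-(4-methylpent-3-en-1-yl)-11-(propan-2-yl)spiro[5.5]undeca-2,8-diene-1,5-dione | COC1=C(C)C(=O)[C@]2(CC(CCC=C(C)C)=CC[C@H]2C(C)C)C(=O)C1(C)C | target

## Step count and least certain steps

Total step count: 19. Longest linear sequence: 15 (steps 1–4 or steps 5–8, then steps 9–19).

Step 16 (key step). Several processes can spoil it: 
- poor facial selection at the allyl terminus;
- the arene turning the other way, so that the silyloxy arm ends cis to the C11 substituent;
- β-hydride loss from the allyl complex towards a conjugated triene before the hindered carbon attacks;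
- transfer of the silyl group between phenoxide oxygens;
- re-ionisation of the allylic C4–C11 bond of the product. 

Fallback, from 26 back to 31: the unsilylated resorcinol 26 is cyclised under the same zerovalent palladium catalysis, so that only C11 has to be controlled by the ligand (enantiomer as required). This should give (11S)-5-hydroxy-3-methoxy-2,4-dimethyl-8-(4-methylpent-3-en-1-yl)-11-(prop-1-en-2-yl)spiro[5.5]undeca-2,4,8-trien-1-one F1, whose spiro carbon is not a fixed centre because the enol can shift between the two arms. Hydrogenation with RhCl(PPh3)3 should give the isopropyl enol (11S)-5-hydroxy-3-methoxy-2,4-dimethyl-8-(4-methylpent-3-en-1-yl)-11-(propan-2-yl)spiro[5.5]undeca-2,4,8-trien-1-one F2. C-Methylation of its enolate (MeI, K2CO3, acetone) should then give 31 together with its spiro epimer (6S,11S)-3-methoxy-2,4,4-trimethyl-8-(4-methylpent-3-en-1-yl)-11-(propan-2-yl)spiro[5.5]undeca-2,8-diene-1,5-dione F3, to be separated by chromatography.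

Step 19 (with step 18). The cyclopropane of 30 sits next to the methoxy enone, so it is a vinylogous donor–acceptor cyclopropane. Cleavage of the ring-fusion bond C5–C6 instead of C5–CH2 would enlarge ring A by one carbon, and aqueous acid would hydrolyse the enol ether. In step 18 the carbenoid may also react at the trisubstituted alkenes, because the silyl enol ether is deactivated by conjugation. 

Fallback, from 29 back to 31, replacing both steps: phenylthiomethylation of the silyl enol ether with PhSCH2Cl and catalytic ZnBr2 in CH2Cl2 (alkylation by a thionium ion, the silyl group leaving as its chloride, no free enolate). This should give the β-keto sulfide (6R,11S)-3-methoxy-2,4-dimethyl-8-(4-methylpent-3-en-1-yl)-4-[(phenylsulfanyl)methyl]-11-(propan-2-yl)spiro[5.5]undeca-2,8-diene-1,5-dione F4, with the new centre at the sulfur-bearing carbon undefined. Desulfurisation with acetone-deactivated Raney Ni in ethanol should then give 31. The site of alkylation (C6, not C2) is to be confirmed by NOE before the sulfur is removed.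

Step 15. Silylation of a symmetric diol can run on to the bis-silyl ether or stop short, so the material is spread over three species. 

Fallback, from 26 back to 27: exhaustive silylation (TBSCl in excess, imidazole, DMF) to (2E,5Z)-6-[(2,6-bis{[tert-butyl(dimethyl)silyl]oxy}-4-methoxy-3,5-dimethylphenyl)methyl]-2,10-dimethylundeca-2,5,9-trien-1-yl methyl carbonate F5, then removal of one silyl group with 1.0 equiv Bu4NF in THF at −78 °C. The phenoxide formed in the first cleavage makes the second aryl–O–Si bond much less prone to attack, so the reaction should stop at 27.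

Step 9. Attack at the γ-carbon of the allylic bromide (SN2′), loss of the Z geometry, or sluggish transmetalation of the hindered aryl group would lower the amount of linear Z product. 

Fallback, from 17 back to 19: transmetalation of 17 with ZnCl2 to chloro[4-methoxy-2,6-bis(methoxymethoxy)-3,5-dimethylphenyl]zinc F6 and Negishi coupling with 16 under Pd(PPh3)4 catalysis. Reductive elimination from the allylpalladium intermediate should take place at the unsubstituted terminus C7.

## Further compounds

F1 | step 16 | (11S)-5-hydroxy-3-methoxy-2,4-dimethyl-8-(4-methylpent-3-en-1-yl)-11-(prop-1-en-2-yl)spiro[5.5]undeca-2,4,8-trien-1-one (spiro centre tautomerically labile, left open) | COC1=C(C)C(=O)C2(CC(CCC=C(C)C)=CC[C@H]2C(C)=C)C(O)=C1C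
F2 | step 16 | (11S)-5-hydroxy-3-methoxy-2,4-dimethyl-8-(4-methylpent-3-en-1-yl)-11-(propan-2-yl)spiro[5.5]undeca-2,4,8-trien-1-one (spiro centre tautomerically labile, left open) | COC1=C(C)C(=O)C2(CC(CCC=C(C)C)=CC[C@H]2C(C)C)C(O)=C1C
F3 | step 16 | (6S,11S)-3-methoxy-2,4,4-trimethyl-8-(4-methylpent-3-en-1-yl)-11-(propan-2-yl)spiro[5.5]undeca-2,8-diene-1,5-dione | COC1=C(C)C(=O)[C@@]2(CC(CCC=C(C)C)=CC[C@H]2C(C)C)C(=O)C1(C)C
F4 | step 19 | (6R,11S)-3-methoxy-2,4-dimethyl-8-(4-methylpent-3-en-1-yl)-4-[(phenylsulfanyl)methyl]-11-(propan-2-yl)spiro[5.5]undeca-2,8-diene-1,5-dione (C4 of the name undefined) | COC1=C(C)C(=O)[C@]2(CC(CCC=C(C)C)=CC[C@H]2C(C)C)C(=O)C1(C)CSc1ccccc1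
F5 | step 15 | (2E,5Z)-6-[(2,6-bis{[tert-butyl(dimethyl)silyl]oxy}-4-methoxy-3,5-dimethylphenyl)methyl]-2,10-dimethylundeca-2,5,9-trien-1-yl methyl carbonate | COc1c(C)c(O[Si](C)(C)C(C)(C)C)c(C/C(CCC=C(C)C)=C\C/C=C(\C)COC(=O)OC)c(O[Si](C)(C)C(C)(C)C)c1C
F6 | step 9 | chloro[4-methoxy-2,6-bis(methoxymethoxy)-3,5-dimethylphenyl]zinc | Cl[Zn]c1c(OCOC)c(C)c(OC)c(C)c1OCOC
A1 | alternative 1 | (1-methyl-1H-imidazol-2-yl){2-(propan-2-yl)-4-[(trimethylsilyl)ethynyl]cyclobutyl}methanone, all-trans | CC(C)[C@@H]1C[C@H](C#C[Si](C)(C)C)[C@H]1C(=O)c1nccn1C
A2 | alternative 1 | (2E)-4-methyl-1-(1-methyl-1H-imidazol-2-yl)pent-2-en-1-one | CC(C)/C=C/C(=O)c1nccn1C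
A3 | alternative 1 | (but-3-en-1-yn-1-yl)trimethylsilane | C=CC#C[Si](C)(C)C
A4 | alternative 2 | methyl 1-(2-methylpropanoyl)-5-(4-methylpent-3-en-1-yl)-2-(propan-2-yl)cyclohex-4-ene-1-carboxylate, ester cis to isopropyl | COC(=O)[C@]1(CC(CCC=C(C)C)=CC[C@H]1C(C)C)C(=O)C(C)C
A5 | alternative 2 | methyl 5-(4-methylpent-3-en-1-yl)cyclohexa-1,4-diene-1-carboxylate | COC(=O)C1=CCC=C(CCC=C(C)C)C1
A6 | alternative 3 | 3-methoxy-2,4,4-trimethyl-8-(4-methylpent-3-en-1-yl)-11-(propan-2-yl)spiro[5.5]undec-2-ene-1,5,9-trione, configuration as in the SMILES | COC1=C(C)C(=O)[C@]2(C[C@H](CCC=C(C)C)C(=O)C[C@H]2C(C)C)C(=O)C1(C)C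
A7 | alternative 3 | 5-methoxy-4,6,6-trimethylcyclohex-4-ene-1,3-dione | COC1=C(C)C(=O)CC(=O)C1(C)C
A8 | alternative 3 | (4E)-6-methyl-2-(4-methylpent-3-en-1-yl)hepta-1,4-dien-3-one | C=C(CCC=C(C)C)C(=O)/C=C/C(C)C
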